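**Route outline**

- Rings: A cyclopentene, B cyclopentane carrying CO2Me, C seven-membered carbocycle, D N-methylpiperidine, E dihydropyran spiro-linked to C and D.
- Cuts, in retrosynthetic order: one ester of a ring B malonate (C–C); the enol ether C–O bond of ring E and the spiro C–CH2 bond; the whole CH2–N(CH3)–CH2 bridge of ring D at its two C–C bonds; the C(sp2)–CH2 bond of ring A; the two C–C bonds that make rings B and C from an alkyne and a vinylcyclopropane; the malonate C–C bonds of an acyclic enyne.
- Enabling feature: both N–CH2 carbons of ring D sit on the two carbons that flank the spiro carbon (the quaternary carbon common to rings B, C and D, and the bridgehead CH). With the spiro carbon as C=O these are the α and α′ carbons of a cycloheptenone, ring D is a 4-piperidone, and its bridge is what a ketone, CH3N=CH2 and one more CH2 give in a double Mannich reaction.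
- Forward order: chain by iridium-catalysed allylic alkylation and Michael addition; rings B and C together by (5+2) cycloaddition; ring A by B-alkyl Suzuki–Miyaura coupling; ring D by double Mannich annulation; one-carbon homologation, Michael addition and cyclodehydration for ring E; Krapcho reaction last.
- Stereochemistry: the ring A/B fusion CH comes from the chiral iridium catalyst and is the only catalyst-set centre. It directs the quaternary carbon (convex-face aminomethylation), the bridgehead follows from the bridge geometry, the spiro carbon from enone attack over the aza bridge, and the ester carbon from convex-face protonation.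

Key step: step 11

Assumption: the enolisable CH next to the masked or free ketone in 10–15, the formyl-bearing CH in 21 and the double-bond geometry of 20 are erased later and are written as one isomer; (E)-pent-2-en-4-yn-1-ol and cyclopropyl vinyl ketone are taken as catalogue compounds.

**Route**

Step 1
Reactants: 1 (E)-pent-2-en-4-yn-1-ol
Product: 3 (E)-5-(trimethylsilyl)pent-2-en-4-yn-1-ol, via bis-silylated enynol 2 (not isolated)
Conditions: EtMgBr (2.2 equiv), THF, 0 °C to rt; Me3SiCl (2.3 equiv); then 1 M HCl, rt
Reagents that add atoms: chlorotrimethylsilane, C[Si](C)(C)Cl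
Why: Double deprotonation gives the alkoxide acetylide, both sites are silylated and dilute acid cleaves only the labile Si–O bond, the standard C-silylation of a terminal alkyne through its magnesium acetylide.

Step 2
Reactants: 3 (E)-5-(trimethylsilyl)pent-2-en-4-yn-1-ol
Product: 4 methyl (E)-5-(trimethylsilyl)pent-2-en-4-yn-1-yl carbonate
Conditions: ClCO2Me, pyridine, CH2Cl2, 0 °C
Reagents that add atoms: methyl chloroformate, COC(=O)Cl
Why: O-acylation of the primary allylic alcohol with a chloroformate installs the carbonate leaving group for the allylic substitution.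

Step 3
Reactants: 4 methyl (E)-5-(trimethylsilyl)pent-2-en-4-yn-1-yl carbonate; 5 dimethyl malonate
Product: 6 dimethyl (R)-2-[5-(trimethylsilyl)pent-1-en-4-yn-3-yl]malonate
Conditions: [Ir(cod)Cl]2 (2 mol %), O,O'-(1,1'-binaphthalene-2,2'-diyl) N,N-bis(1-phenylethyl)phosphoramidite (4 mol %, the enantiomer that gives the R product), 1,5,7-triazabicyclo[4.4.0]dec-5-ene (8 mol %), THF, rt
Reagents that add atoms: none
Why: Iridium-catalysed asymmetric allylic alkylation, in which the cyclometalated iridium phosphoramidite complex ionises the carbonate to an allyl complex that the malonate attacks at the terminus bearing the conjugating silylalkynyl group (branched product), the chiral ligand fixing the face of attack and so the (R) centre that becomes the ring A/B fusion CH, with the methoxide released from the carbonate acting as base.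

Step 4
Reactants: 6 dimethyl (R)-2-[5-(trimethylsilyl)pent-1-en-4-yn-3-yl]malonate; 7 cyclopropyl vinyl ketone
Product: 8 dimethyl (R)-2-(3-cyclopropyl-3-oxopropyl)-2-[5-(trimethylsilyl)pent-1-en-4-yn-3-yl]malonate
Conditions: 7 (1.3 equiv), Cs2CO3 (0.2 equiv), MeCN, 0 °C to rt
Reagents that add atoms: none
Why: Base-catalysed Michael addition of the remaining malonate C–H to the unhindered enone, the carbonate base in acetonitrile being too weak to touch the allylic propargylic stereocentre or the alkynyl C–Si bond.

Step 5
Reactants: 8 cyclopropyl ketone enyne
Product: 9 (Z)-siloxy vinylcyclopropane enyne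
Conditions: t-BuMe2SiOTf (1.3 equiv), Et3N (2 equiv), CH2Cl2, 0 °C
Reagents that add atoms: tert-butyldimethylsilyl trifluoromethanesulfonate, CC(C)(C)[Si](C)(C)OS(=O)(=O)C(F)(F)F
Why: Soft enolisation and O-silylation of the ketone, which goes toward the chain CH2 because enolisation toward the ring would give a strained alkylidenecyclopropane, delivering the 1-siloxy vinylcyclopropane needed for the cycloaddition.

Step 6
Reactants: 9 (Z)-siloxy vinylcyclopropane enyne
Product: 10 bicyclo[5.3.0]decadiene cycloadduct (rings B and C)
Conditions: [Rh(CO)2Cl]2 (5 mol %), ClCH2CH2Cl, 80 °C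
Reagents that add atoms: none
Why: Rhodium-catalysed intramolecular (5+2) cycloaddition of a vinylcyclopropane with a tethered alkyne (cyclopropane cleavage, alkyne insertion, reductive elimination) should form ring B and cycloheptadiene ring C at once with the silyl enol ether and the vinylsilane in defined positions, the alkyne being a far better 2π partner than the equally tethered vinyl group and the new ring-fusion CH needing no control because it later becomes enolisable.

Step 7
Reactants: 10 bicyclo[5.3.0]decadiene cycloadduct
Product: 11 bicyclic dioxolane
Conditions: HOCH2CH2OH (10 equiv), camphor-10-sulfonic acid (10 mol %), CH2Cl2, rt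
Reagents that add atoms: ethane-1,2-diol, OCCO
Why: Acid-catalysed transacetalisation of the silyl enol ether (C-protonation at the former cyclopropane carbon, capture of the silyloxocarbenium ion by the diol, loss of silanol) should give the ketal directly, so that no enolisable β,γ-unsaturated ketone is exposed to N-iodosuccinimide, 9-BBN or Cs2CO3 in the next two steps.

Step 8
Reactants: 11 bicyclic dioxolane
Product: 12 alkenyl iodide
Conditions: N-iodosuccinimide (1.3 equiv), 2,6-lutidine (0.5 equiv), (CF3)2CHOH, 0 °C
Reagents that add atoms: N-iodosuccinimide, O=C1CCC(=O)N1I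
Why: Ipso-iododesilylation of a vinylsilane, in which the iodonium source adds to the silicon-bearing carbon (β-silyl-stabilised tertiary cation) and loss of the silyl group returns the tetrasubstituted double bond as the alkenyl iodide, the monosubstituted vinyl group being much less nucleophilic.

Step 9
Reactants: 12 alkenyl iodide
Product: 14 tricyclic ketal, via B-alkyl-9-BBN adduct 13 (not isolated)
Conditions: 9-BBN (9-borabicyclo[3.3.1]nonane, 1.5 equiv), THF, 0 °C to rt; then Pd(dppf)Cl2 (10 mol %), AsPh3 (10 mol %), Cs2CO3 (3 equiv), DMF/H2O, 50 °C
Reagents that add atoms: none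
Why: Anti-Markovnikov hydroboration of the monosubstituted alkene followed by intramolecular B-alkyl Suzuki–Miyaura coupling (oxidative addition of zerovalent palladium into the C–I bond, base-assisted alkyl transfer from boron, reductive elimination) should close five-membered ring A without touching the stereocentres.

Step 10
Reactants: 14 tricyclic ketal
Product: 15 carbotricyclic ketone
Conditions: pyridinium p-toluenesulfonate (0.3 equiv), acetone/H2O (10:1), 50 °C
Reagents that add atoms: water, O
Why: Mild acid hydrolysis of the dioxolane releases the β,γ-unsaturated cycloheptenone, whose α-CH is epimerisable, and any conjugated enone isomer formed would enter the next step through the same dienol.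

Step 11
Reactants: 15 carbotricyclic ketone; 16 1,3,5-trimethyl-1,3,5-triazinane
Product: 19 bridged amino ketone, via secondary Mannich base 17 (not isolated), via tethered iminium ion 18 (not isolated)
Conditions: 16 (0.8 equiv), CF3CO2H (3 equiv), MeCN, 60 °C; aq. NaHCO3 work-up
Reagents that add atoms: none
Why: Acid opens the triazinane to N-methylmethaniminium ions, the enol toward the unhindered α-CH2 is aminomethylated to give 17, aminal exchange with a second iminium equivalent (loss of methylamine) converts its N–H into the N-methyleneiminium ion 18, and the conjugated dienol on the other side attacks this tethered iminium through its α-carbon to create the quaternary centre. The closest known reaction is the piperidone-forming double Mannich annulation of cycloalkanones that gives 3-azabicyclo[3.3.1]nonan-9-ones and their ring homologues, here run across a cycloheptenone so that an 8-methyl-8-azabicyclo[4.3.1]dec-2-en-10-one results. Ring D closes by 6-endo-trig attack on the C=N+ carbon with the enol C=C inside the forming ring (6-enolendo), through a chair-like six-membered transition state. The quaternary stereocentre is controlled by the ring A/B fusion centre, the N–CH2 carbon entering on the convex face syn to the ring-fusion hydrogen, and the bridgehead CH has no freedom because the three-atom bridge can only span the two α-carbons cis. The step needs α- and not γ-attack of the dienol and a single annulation: the six-membered tether excludes the γ-carbon (it would be an eight-membered closure), the ketone has only these two α-positions, the malonate carbon has no hydrogen, and a Mannich base at a quaternary or bridgehead carbon cannot β-eliminate, so reversible aminomethylation, any vinylogous adduct and the conjugated ketone isomer should all funnel into 19.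

Step 12
Reactants: 19 bridged amino ketone
Product: 20 exocyclic methyl enol ether
Conditions: Ph3P(CH2OMe)Cl (3 equiv), KN(SiMe3)2 (2.8 equiv), THF, 0 °C to 50 °C
Reagents that add atoms: (methoxymethyl)triphenylphosphonium chloride, COC[P+](c1ccccc1)(c1ccccc1)c1ccccc1.[Cl-]
Why: Wittig methoxymethylenation, workable with excess ylide on this hindered carbonyl because the bridging ketone cannot enolise (bridgehead CH on one side, quaternary carbon on the other) and the malonate has no acidic hydrogen, the E/Z isomers converging in the next step.

Step 13
Reactants: 20 exocyclic methyl enol ether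
Product: 21 bridge aldehyde
Conditions: 2 M HCl, THF, rt; then aq. NaHCO3
Reagents that add atoms: water, O
Why: Acid hydrolysis of the enol ether (C-protonation at the bridging carbon, collapse of the hemiacetal) completes the one-carbon homologation, the new CH being planarised again in the next step.

Step 14
Reactants: 21 bridge aldehyde; 22 ethyl vinyl ketone
Product: 23 keto aldehyde with the spiro quaternary carbon
Conditions: 22 (1.5 equiv), DBU (0.2 equiv), MeCN, 0 °C to rt
Reagents that add atoms: none
Why: Base-catalysed Michael addition of an α-branched aldehyde through its exocyclic enolate, the enone being expected to approach over the smaller CH2–N(CH3)–CH2 bridge (two axial C–H bonds only) and not over the four-carbon bridge that carries rings A and B, which places the oxopentyl chain syn to nitrogen and the formyl group over the carbocycle and so sets the spiro carbon.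

Step 15
Reactants: 23 keto aldehyde
Product: 24 hydroxy ketone
Conditions: NaBH4 (0.5 equiv), MeOH/CH2Cl2 (1:1), −78 °C; acetone, then aq. NH4Cl
Reagents that add atoms: none
Why: Chemoselective borohydride reduction, since at low temperature in methanol/dichloromethane an aldehyde is reduced far faster than a dialkyl ketone or an ester, so the formyl group should be reduced alone and the product may rest as its cyclic hemiketal.

Step 16
Reactants: 24 hydroxy ketone
Product: 25 spiro dihydropyran diester
Conditions: TsOH·H2O (1.3 equiv), 4 Å molecular sieves, PhH, 80 °C; then Et3N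
Reagents that add atoms: none
Why: Acid-catalysed cyclodehydration, in which the δ-hydroxy ketone closes to the six-membered hemiketal and loses water toward the ring CH2 to give the endocyclic trisubstituted enol ether, the more stable of the possible enol ethers, the extra acid covering the basic nitrogen.

Step 17
Reactants: 25 spiro dihydropyran diester
Product: 26 target CNP0159589.3
Conditions: LiCl (5 equiv), H2O (3 equiv), Me2SO, 150 °C
Reagents that add atoms: none
Why: Krapcho dealkoxycarbonylation, in which chloride demethylates one ester, the carboxylate loses CO2 and the ester enolate is protonated on the convex face of ring B (the face of the ring-fusion hydrogen, opposite the ring A CH2 and the spiro carbon), leaving CO2Me anti to the ring-fusion hydrogen while enol ether and amine tolerate the neutral to basic medium.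

**Compound list**

1 | (E)-pent-2-en-4-yn-1-ol | OC/C=C/C#C | starting material
2 | trimethyl{[(E)-5-(trimethylsilyl)pent-2-en-4-yn-1-yl]oxy}silane (bis-silylated enynol) | C[Si](C)(C)OC/C=C/C#C[Si](C)(C)C | intermediate
3 | (E)-5-(trimethylsilyl)pent-2-en-4-yn-1-ol | OC/C=C/C#C[Si](C)(C)C | intermediate
4 | methyl (E)-5-(trimethylsilyl)pent-2-en-4-yn-1-yl carbonate | COC(=O)OC/C=C/C#C[Si](C)(C)C | intermediate
5 | dimethyl malonate | COC(=O)CC(=O)OC | starting material
6 | dimethyl (R)-2-[5-(trimethylsilyl)pent-1-en-4-yn-3-yl]malonate | C=C[C@@H](C#C[Si](C)(C)C)C(C(=O)OC)C(=O)OC | intermediate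
7 | cyclopropyl vinyl ketone (1-cyclopropylprop-2-en-1-one) | C=CC(=O)C1CC1 | starting material
8 | dimethyl (R)-2-(3-cyclopropyl-3-oxopropyl)-2-[5-(trimethylsilyl)pent-1-en-4-yn-3-yl]malonate | C=C[C@@H](C#C[Si](C)(C)C)C(C(=O)OC)(C(=O)OC)CCC(=O)C1CC1 | intermediate
9 | dimethyl (R)-2-[(Z)-3-(tert-butyldimethylsilyloxy)-3-cyclopropylprop-2-en-1-yl]-2-[5-(trimethylsilyl)pent-1-en-4-yn-3-yl]malonate | C=C[C@@H](C#C[Si](C)(C)C)C(C(=O)OC)(C(=O)OC)C/C=C(\O[Si](C)(C)C(C)(C)C)C1CC1 | intermediate
10 | dimethyl 8-(tert-butyldimethylsilyloxy)-3-ethenyl-4-(trimethylsilyl)-3,5,6,8a-tetrahydroazulene-2,2(1H)-dicarboxylate, 3-H and 8a-H cis as drawn | C=C[C@H]1C2=C([Si](C)(C)C)CCC=C(O[Si](C)(C)C(C)(C)C)[C@H]2CC1(C(=O)OC)C(=O)OC | intermediate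
11 | dimethyl 3-ethenyl-8,8-(ethylenedioxy)-4-(trimethylsilyl)-3,5,6,7,8,8a-hexahydroazulene-2,2(1H)-dicarboxylate | C=C[C@H]1C2=C([Si](C)(C)C)CCCC3(OCCO3)[C@H]2CC1(C(=O)OC)C(=O)OC | intermediate
12 | dimethyl 3-ethenyl-8,8-(ethylenedioxy)-4-iodo-3,5,6,7,8,8a-hexahydroazulene-2,2(1H)-dicarboxylate | C=C[C@H]1C2=C(I)CCCC3(OCCO3)[C@H]2CC1(C(=O)OC)C(=O)OC | intermediate
13 | B-alkyl adduct: 12 with the ethenyl group converted into CH2CH2–B(9-borabicyclo[3.3.1]nonan-9-yl) | C1CCC2CCCC1B2CC[C@H]3C4=C(I)CCCC5(OCCO5)[C@H]4CC3(C(=O)OC)C(=O)OC | intermediate
14 | tricyclic ketal: ethylene ketal of ketone 15 | O1CCOC12CCCC3=C4[C@@H]2CC(C(=O)OC)(C(=O)OC)[C@H]4CC3 | intermediate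
15 | carbotricyclic ketone: cyclopentene ring A and cyclopentane ring B fused at a C(sp2)–CH bond, cycloheptenone ring C peri-fused through the same sp2 carbon; tetrasubstituted C=C common to rings A and C and β,γ to the C=O; C(CO2Me)2 in ring B next to the ring-fusion CH; ketone α-CH drawn with H cis to the ring-fusion H | O=C1CCCC2=C3[C@@H]1CC(C(=O)OC)(C(=O)OC)[C@H]3CC2 | intermediate
16 | 1,3,5-trimethyl-1,3,5-triazinane | CN1CN(C)CN(C)C1 | starting material
17 | secondary Mannich base: 15 with CH2NHCH3 on the α-CH2 carbon of the ketone | O=C1[C@@H](CNC)CCC2=C3[C@@H]1CC(C(=O)OC)(C(=O)OC)[C@H]3CC2 | intermediate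
18 | tethered iminium ion: 17 with its nitrogen as N(CH3)=CH2+, trifluoroacetate salt | O=C1[C@@H](C[N+](C)=C)CCC2=C3[C@@H]1CC(C(=O)OC)(C(=O)OC)[C@H]3CC2.[O-]C(=O)C(F)(F)F | intermediate
19 | bridged amino ketone: 8-methyl-8-azabicyclo[4.3.1]dec-2-en-10-one core (rings C and D) with rings A and B fused on; N–CH2 on the quaternary carbon cis to the ring-fusion H; gem-dimethyl diester in ring B | O=C2[C@@H]1CCC3=C4[C@H](CC3)C(C(=O)OC)(C(=O)OC)C[C@@]42CN(C)C1 | intermediate
20 | exocyclic methyl enol ether: C=O of 19 replaced by C=CH–OCH3 (E/Z mixture) | COC=C2[C@@H]1CCC3=C4[C@H](CC3)C(C(=O)OC)(C(=O)OC)C[C@@]42CN(C)C1 | intermediate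
21 | bridge aldehyde: bridging carbon of 19 as CH–CHO, formyl drawn over the four-carbon bridge | O=C[C@@H]2[C@@H]1CCC3=C4[C@H](CC3)C(C(=O)OC)(C(=O)OC)C[C@@]42CN(C)C1 | intermediate
22 | ethyl vinyl ketone (pent-1-en-3-one) | CCC(=O)C=C | starting material
23 | keto aldehyde: bridging carbon quaternary, 3-oxopentyl chain syn to the aza bridge, CHO over the four-carbon bridge | CCC(=O)CC[C@@]2(C=O)[C@@H]1CCC3=C4[C@H](CC3)C(C(=O)OC)(C(=O)OC)C[C@@]42CN(C)C1 | intermediate
24 | hydroxy ketone: 23 with CHO reduced to CH2OH | CCC(=O)CC[C@@]2(CO)[C@@H]1CCC3=C4[C@H](CC3)C(C(=O)OC)(C(=O)OC)C[C@@]42CN(C)C1 | intermediate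
25 | spiro dihydropyran diester: 6-ethyl-3,4-dihydro-2H-pyran spiro-fused through its C3 at the bridging carbon, ring B still C(CO2Me)2 | CCC1=CC[C@@]2(CO1)[C@@H]1CCC3=C4[C@H](CC3)C(C(=O)OC)(C(=O)OC)C[C@@]42CN(C)C1 | intermediate
26 | target CNP0159589.3: 25 with one ester removed, CO2Me anti to the ring-fusion H | CCC1=CC[C@@]2(CO1)[C@@H]1CCC3=C4[C@H](CC3)[C@H](C(=O)OC)C[C@@]42CN(C)C1 | target

**Step count**

Total: 17 steps. Longest linear sequence: 17 steps (1 to 26).

**Steps most likely to fail**

1. Step 11. The dienol may be aminomethylated at its γ-carbon, or the reaction may stop after the first Mannich event because the ring-closing attack at the hindered methine is too slow, giving open Mannich bases and a conjugated alkene. The fallback makes the quaternary C–C bond first under enolate control and leaves the easy closure for last. It sets out from 15. KOt-Bu (THF, 0 °C) gives the extended potassium enolate, which is aminomethylated at its α-carbon on the convex face with preformed N-benzyl-N-methylmethaniminium chloride (−78 °C) to give the benzyl(methyl)aminomethyl ketone F1. Hydrogenolysis (H2, Pd(OH)2/C, MeOH) gives the secondary amine F2. Paraformaldehyde and CF3CO2H in MeCN at 60 °C convert its N–H into the N-methyleneiminium ion, which closes onto the only remaining enolisable position, the α-CH2, and the route is rejoined at 19.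

2. Step 14. The enone may approach the exocyclic enolate over the four-carbon bridge instead of the aza bridge, giving reversed or poor facial selectivity at the spiro carbon. The fallback uses the same facial bias but swaps the order in which the two substituents arrive. It sets out from 21. Crossed aldol reaction with aqueous formaldehyde (K2CO3, THF, rt) places CH2OH on the face the electrophile prefers and gives the hydroxymethyl aldehyde F3. Wittig reaction of its formyl group with Ph3P=CHC(O)Et (toluene, 90 °C) gives the (E)-enone F4. Conjugate reduction with [(Ph3P)CuH]6 (benzene, rt) gives the hydroxy ketone, and the route is rejoined at 24.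

3. Step 17. At 150 °C the ester enolate may be protonated, or the product epimerised, under thermodynamic control, which would put the ester cis to the ring-fusion hydrogen. The fallback sets the centre in a separate kinetic step. It sets out from 25. The Krapcho reaction is run as before and the epimeric ester F5 (alone or mixed with 26) is deprotonated with LiN(i-Pr)2 (THF, −78 °C). The enolate is quenched at −78 °C with the hindered proton donor 2,6-di-tert-butyl-4-methylphenol, which should deliver the proton to the convex face, and the route is rejoined at 26.

**Further compounds**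

F1 | step 11 | benzyl(methyl)aminomethyl ketone: 15 with CH2N(CH3)CH2Ph on the ketone α-carbon of ring B, cis to the ring-fusion H | O=C1CCCC2=C3[C@H](CC2)C(C(=O)OC)(C(=O)OC)C[C@@]31CN(C)Cc5ccccc5
F2 | step 11 | secondary amine: 15 with CH2NHCH3 on the ketone α-carbon of ring B, cis to the ring-fusion H | O=C1CCCC2=C3[C@H](CC2)C(C(=O)OC)(C(=O)OC)C[C@@]31CNC
F3 | step 14 | hydroxymethyl aldehyde: bridging carbon of 21 quaternary with CH2OH over the four-carbon bridge and CHO syn to the aza bridge | O=C[C@@]2(CO)[C@@H]1CCC3=C4[C@H](CC3)C(C(=O)OC)(C(=O)OC)C[C@@]42CN(C)C1
F4 | step 14 | (E)-enone: F3 with CHO converted into (E)-CH=CH–C(O)CH2CH3 | CCC(=O)/C=C/[C@@]2(CO)[C@@H]1CCC3=C4[C@H](CC3)C(C(=O)OC)(C(=O)OC)C[C@@]42CN(C)C1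
F5 | step 17 | epimer of 26 at the ester-bearing carbon (CO2Me cis to the ring-fusion H) | CCC1=CC[C@@]2(CO1)[C@@H]1CCC3=C4[C@H](CC3)[C@@H](C(=O)OC)C[C@@]42CN(C)C1
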